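Ring atoms are numbered C1 (CMe2), C2 (CHBr), C3, C4 (CHCl), C5, C6 (CHCl), side chain C7=, C8. The key step exploits two features of the six-membered carbocycle: chlorine on C6 sits beside quaternary C1, where substitution cannot place it, and C2 and C8 lie on the same side of C3=C7, as if an oxygen once bridged them in a furan. Everything rests on disconnecting C1–C2 and C6–Cl together: one Cl+ transfer to a prenyl alkene closes the ring onto the α-carbon of a 3-substituted furan, and the C4 ester stereocentre sets C6. The precursor is the (R)-pivalate of 1-(furan-3-yl)-4-methylpent-3-en-1-ol.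

Key step: step 4

Assumption: with furan-3-carbaldehyde the (R)-phosphoric acid is taken to give the (R)-carbinol, as it does with aryl aldehydes; atom labels C1–C8 are those of the target throughout, and CIP labels (R/S, E/Z) change with the substituents even where the spatial arrangement does not.

Step 1
Reactants: 1 furan-3-carbaldehyde; 2 allylboronic acid pinacol ester
Product: 4 (R)-1-(furan-3-yl)but-3-en-1-ol, via borate ester 3 (not isolated)
Conditions: (R)-3,3′-bis(2,4,6-triisopropylphenyl)-1,1′-binaphthyl-2,2′-diyl hydrogen phosphate (5 mol%), toluene, −30 °C; then aq. NaHCO3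
Reagents that add atoms: allylboronic acid pinacol ester (2), C=CCB1OC(C)(C)C(C)(C)O1
Why: Chiral phosphoric acid-catalysed allylboration: the acid activates the boronate in a closed six-membered transition state and its (R)-binaphthyl pocket should expose the aldehyde face that leads to the (R)-carbinol (the future C4), and the O–B bond of 3 is hydrolysed on work-up.

Step 2
Reactants: 4 (R)-1-(furan-3-yl)but-3-en-1-ol; 5 pivaloyl chloride
Product: 6 (R)-1-(furan-3-yl)but-3-en-1-yl pivalate
Conditions: pyridine, 4-(dimethylamino)pyridine (cat.), CH2Cl2, 0 °C to rt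
Reagents that add atoms: pivaloyl chloride (5), CC(C)(C)C(=O)Cl
Why: Nucleophile-catalysed acylation of the secondary alcohol with retention at C4; an ester is chosen because a free hydroxyl or an ether oxygen would trap the cation of step 4 as a tetrahydrofuran, and a pivalate is a poor leaving group at the furylic carbon.

Step 3
Reactants: 6 (R)-1-(furan-3-yl)but-3-en-1-yl pivalate; 7 2-methylbut-2-ene
Product: 8 (R)-1-(furan-3-yl)-4-methylpent-3-en-1-yl pivalate
Conditions: second-generation Grubbs catalyst (H2IMes)(PCy3)Cl2Ru=CHPh (3 mol%), neat 2-methylbut-2-ene (excess), 35 °C, sealed tube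
Reagents that add atoms: 2-methylbut-2-ene (7), CC=C(C)C
Why: Olefin cross-metathesis: the terminal alkene exchanges its =CH2 end for =CMe2 with the excess trisubstituted partner (propene escapes), the prenyl product is too hindered to re-enter the cycle, and furan, ester and C4 are spectators.

Step 4
Reactants: 8 (R)-1-(furan-3-yl)-4-methylpent-3-en-1-yl pivalate
Product: 9 (4R,6S)-6-chloro-7,7-dimethyl-4,5,6,7-tetrahydro-1-benzofuran-4-yl pivalate
Conditions: Et2SCl·SbCl6 (1.1 equiv, added slowly in MeNO2), 2,6-di-tert-butyl-4-methylpyridine (1.2 equiv), MeNO2, −25 °C, 10 min; then aq. NaHCO3/Na2SO3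
Reagents that add atoms: chlorodiethylsulfonium hexachloroantimonate, CC[S+](Cl)CC.Cl[Sb-](Cl)(Cl)(Cl)(Cl)Cl
Why: The sulfonium salt hands Cl+ to the trisubstituted C6=C1 alkene, the chloronium ion opens at tertiary C1 as the furan α-carbon C2 attacks anti to chlorine, and loss of the C2 proton to the hindered pyridine restores the furan, so C6–Cl and C1–C2 form in one operation. The closest known reaction type is the halonium-induced cation–olefin cyclization with halodiethylsulfonium hexachloroantimonates and arene terminators, together with furan-terminated cationic cyclizations. The one new ring, the six-membered carbocycle, closes 6-endo-trig with respect to the alkene through a chair-like arrangement. The new stereocentre C6 is controlled by C4: with chlorine equatorial after anti addition and the pivalate pseudo-equatorial, the chair should lead to the 4,6-cis (4R,6S) product. Three selectivities are needed: Cl+ must choose the alkene over the furan (the furan is inductively deactivated by the acyloxy-bearing carbon, and the prenyl alkene is the more accessible π-donor), C2 must win over C7 (the inherent α- over β-preference of a furan), and C4 must not ionise (the pivalate is a poor nucleofuge, its carbonyl can reach C1 only through a seven-membered ring, and the base removes the acid).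

Step 5
Reactants: 9 (4R,6S)-6-chloro-7,7-dimethyl-4,5,6,7-tetrahydro-1-benzofuran-4-yl pivalate
Product: 10 (4R,6S)-6-chloro-7,7-dimethyl-4,5,6,7-tetrahydro-1-benzofuran-4-ol
Conditions: i-Bu2AlH (2.5 equiv), CH2Cl2, −78 °C; aq. potassium sodium tartrate
Reagents that add atoms: none
Why: Hydride cleavage of the ester (the pivaloyl group leaves as neopentyl alcohol) frees the C4 hydroxyl that must direct step 7, with no bond to C4 broken and with the furan and the neopentyl C6–Cl bond inert to the reagent at −78 °C.

Step 6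
Reactants: 10 (4R,6S)-6-chloro-7,7-dimethyl-4,5,6,7-tetrahydro-1-benzofuran-4-ol
Product: 12 (4R,6S)-6-chloro-4,7a-dihydroxy-7,7-dimethyl-5,6,7,7a-tetrahydro-1-benzofuran-2(4H)-one (7a epimers), via furan endoperoxide 11 (not isolated)
Conditions: O2, hν (visible), 5,10,15,20-tetraphenylporphyrin (cat.), i-Pr2NEt, CH2Cl2, −78 °C to rt
Reagents that add atoms: dioxygen, O=O
Why: Dye-sensitised [4+2] cycloaddition of singlet oxygen across the furan α-carbons C2 and C8 gives 11, and the amine then triggers a Kornblum–DeLaMare fragmentation at C8, the only peroxide-bearing carbon with a hydrogen, so that C8 becomes the lactone carbonyl and C2 a hemiketal carbon (epimeric, erased in step 7) while C4 and C6 are untouched.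

Step 7
Reactants: 12 (4R,6S)-6-chloro-4,7a-dihydroxy-7,7-dimethyl-5,6,7,7a-tetrahydro-1-benzofuran-2(4H)-one
Product: 15 (4R,6S,7aS)-6-chloro-4-hydroxy-7,7-dimethyl-5,6,7,7a-tetrahydro-1-benzofuran-2(4H)-one, via open keto acid 13 (not isolated), via anti hydroxy acid 14 (not isolated)
Conditions: Me4NBH(OAc)3 (5 equiv), MeCN/AcOH (1:1), −20 °C to rt
Reagents that add atoms: none
Why: Hydroxyl-directed triacetoxyborohydride reduction (Saksena–Evans reduction): the hemiketal opens reversibly to keto acid 13, the C4 hydroxyl exchanges onto boron and delivers hydride to the C2 carbonyl from its own face through a six-membered transition state, which sets C2–O anti to C4–O and trans to C6–Cl (the epimer that undirected axial attack of a small hydride would not give), and the Z hydroxy acid 14 lactonises at once.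

Step 8
Reactants: 15 (4R,6S,7aS)-6-chloro-4-hydroxy-7,7-dimethyl-5,6,7,7a-tetrahydro-1-benzofuran-2(4H)-one
Product: 16 (4S,6S,7aR)-4,6-dichloro-7,7-dimethyl-5,6,7,7a-tetrahydro-1-benzofuran-2(4H)-one
Conditions: PPh3, Cl3CC(O)CCl3, CH2Cl2, 0 °C
Reagents that add atoms: hexachloroacetone, ClC(Cl)(Cl)C(=O)C(Cl)(Cl)Cl
Why: Appel-type deoxychlorination: chloride displaces the C4 oxyphosphonium group by SN2 with inversion (4R to 4S, chlorine now trans to C6–Cl), and because C3=C7 is conjugated to the lactone carbonyl neither ionisation at C4 nor SN2′ attack at C7 should compete.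

Step 9
Reactants: 16 (4S,6S,7aR)-4,6-dichloro-7,7-dimethyl-5,6,7,7a-tetrahydro-1-benzofuran-2(4H)-one
Product: 18 (1R,3S,5S,6E)-3,5-dichloro-6-(2-hydroxyethylidene)-2,2-dimethylcyclohexan-1-ol, via lactol 17 (not isolated)
Conditions: i-Bu2AlH (4 equiv), CH2Cl2, −78 to −20 °C; aq. potassium sodium tartrate
Reagents that add atoms: none
Why: Lactone reduction by two 1,2-hydride additions through lactol 17 gives the allylic 1,4-diol; the cis C2/C8 geometry is inherited from the ring (CIP label E here), no stereocentre is touched and the alkyl chlorides are inert to the reagent at low temperature.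

Step 10
Reactants: 18 (1R,3S,5S,6E)-3,5-dichloro-6-(2-hydroxyethylidene)-2,2-dimethylcyclohexan-1-ol
Product: 20 (2S,3Z,4S,6S)-2-bromo-3-(2-bromoethylidene)-4,6-dichloro-1,1-dimethylcyclohexane, via monobromide 19 (not isolated)
Conditions: CBr4 (3 equiv), PPh3 (3 equiv, added last in portions), CH2Cl2, −20 to 0 °C
Reagents that add atoms: carbon tetrabromide, BrC(Br)(Br)Br
Why: Appel bromination: the primary allylic C8 hydroxyl reacts first to give 19, whose electron-withdrawing CH2Br group disfavours SN2′ capture at C7, and bromide then displaces the C2 oxyphosphonium group by SN2 with inversion (2R to 2S), which places bromine cis to C6–Cl as in the target.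

Compound list
1 | furan-3-carbaldehyde | O=Cc1ccoc1 | starting material
2 | allylboronic acid pinacol ester | C=CCB1OC(C)(C)C(C)(C)O1 | starting material
3 | (R)-2-{[1-(furan-3-yl)but-3-en-1-yl]oxy}-4,4,5,5-tetramethyl-1,3,2-dioxaborolane (formed in situ) | C=CC[C@@H](OB1OC(C)(C)C(C)(C)O1)c1ccoc1 | intermediate
4 | (R)-1-(furan-3-yl)but-3-en-1-ol | C=CC[C@@H](O)c1ccoc1 | intermediate
5 | pivaloyl chloride | CC(C)(C)C(=O)Cl | starting material
6 | (R)-1-(furan-3-yl)but-3-en-1-yl pivalate | C=CC[C@@H](OC(=O)C(C)(C)C)c1ccoc1 | intermediate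
7 | 2-methylbut-2-ene | CC=C(C)C | starting material
8 | (R)-1-(furan-3-yl)-4-methylpent-3-en-1-yl pivalate | CC(C)=CC[C@@H](OC(=O)C(C)(C)C)c1ccoc1 | intermediate
9 | (4R,6S)-6-chloro-7,7-dimethyl-4,5,6,7-tetrahydro-1-benzofuran-4-yl pivalate | CC1(C)c2occc2[C@H](OC(=O)C(C)(C)C)C[C@@H]1Cl | intermediate
10 | (4R,6S)-6-chloro-7,7-dimethyl-4,5,6,7-tetrahydro-1-benzofuran-4-ol | CC1(C)c2occc2[C@H](O)C[C@@H]1Cl | intermediate
11 | (4R,6S)-6-chloro-7,7-dimethyl-2,7a-epidioxy-2,4,5,6,7,7a-hexahydro-1-benzofuran-4-ol (bridgehead configuration not defined, formed in situ) | CC1(C)C23OOC(C=C2[C@H](O)C[C@@H]1Cl)O3 | intermediate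
12 | (4R,6S)-6-chloro-4,7a-dihydroxy-7,7-dimethyl-5,6,7,7a-tetrahydro-1-benzofuran-2(4H)-one (7a epimers) | CC1(C)C2(O)OC(=O)C=C2[C@H](O)C[C@@H]1Cl | intermediate
13 | (2Z)-2-[(4S,6R)-4-chloro-6-hydroxy-3,3-dimethyl-2-oxocyclohexylidene]acetic acid (ring-opened tautomer of 12, formed in situ) | CC1(C)C(=O)/C(=C\C(=O)O)[C@H](O)C[C@@H]1Cl | intermediate
14 | (2Z)-2-[(2S,4S,6R)-4-chloro-2,6-dihydroxy-3,3-dimethylcyclohexylidene]acetic acid (formed in situ) | CC1(C)[C@@H](O)/C(=C\C(=O)O)[C@H](O)C[C@@H]1Cl | intermediate
15 | (4R,6S,7aS)-6-chloro-4-hydroxy-7,7-dimethyl-5,6,7,7a-tetrahydro-1-benzofuran-2(4H)-one | CC1(C)[C@H]2OC(=O)C=C2[C@H](O)C[C@@H]1Cl | intermediate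
16 | (4S,6S,7aR)-4,6-dichloro-7,7-dimethyl-5,6,7,7a-tetrahydro-1-benzofuran-2(4H)-one | CC1(C)[C@H]2OC(=O)C=C2[C@@H](Cl)C[C@@H]1Cl | intermediate
17 | (4S,6S,7aR)-4,6-dichloro-7,7-dimethyl-2,4,5,6,7,7a-hexahydro-1-benzofuran-2-ol (C2 epimers, formed in situ as its aluminium alkoxide) | CC1(C)[C@H]2OC(O)C=C2[C@@H](Cl)C[C@@H]1Cl | intermediate
18 | (1R,3S,5S,6E)-3,5-dichloro-6-(2-hydroxyethylidene)-2,2-dimethylcyclohexan-1-ol | CC1(C)[C@@H](O)/C(=C\CO)[C@@H](Cl)C[C@@H]1Cl | intermediate
19 | (1R,3S,5S,6E)-6-(2-bromoethylidene)-3,5-dichloro-2,2-dimethylcyclohexan-1-ol (formed in situ) | CC1(C)[C@@H](O)/C(=C\CBr)[C@@H](Cl)C[C@@H]1Cl | intermediate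
20 | (2S,3Z,4S,6S)-2-bromo-3-(2-bromoethylidene)-4,6-dichloro-1,1-dimethylcyclohexane | CC1(C)[C@H](Br)/C(=C\CBr)[C@@H](Cl)C[C@@H]1Cl | target

Total step count: 10
Longest linear sequence: 10 steps (1 to 20)

Steps most likely to fail

Step 4. What may go wrong: the electrophilic chlorine is transferred to the furan nucleus (ring chlorination) instead of the alkene, so the cation never forms. Fallback (sets out from 1, returns at 12): the furan is made electron-poor with a carboxyl group that is expelled later. In situ masking of the aldehyde of 1 as its lithium morpholide adduct, lithiation of the remote α-position with s-BuLi and quenching with ClCO2Me should give furoate aldehyde F1. Steps 1–3 applied as above (with 2, 5 and 7) lead through borate F2 to alcohol F3, pivalate F4 and prenyl ester F5. A 2-furoate resists ring chlorination but is still alkylated at its free α-carbon, the normal site of Friedel–Crafts attack, so the same Cl+ closure should give bicyclic furoate F6. LiOH (aq. MeOH, 50 °C) cleaves both esters to hydroxy acid F7, and dye-sensitised photooxygenation of this furoic acid gives endoperoxide F8, which loses CO2 and delivers 12.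

Step 7. What may go wrong: the hemiketal stays closed so that no hydride is delivered, or an undirected background reduction erodes the facial selectivity at C2. Fallback (sets out from 12, returns at 15): the ring-opened form is fixed before reduction. Me3SiCHN2 in MeOH/toluene methylates the carboxylic acid tautomer to keto ester F9, a free β-hydroxy ketone of the kind on which Me4NBH(OAc)3 delivery is standard. The resulting anti diol ester F10 lactonises with loss of methanol (catalytic TsOH if needed) to 15.

Step 10. What may go wrong: at the shielded C2 the oxyphosphonium ion pair collapses by allylic transposition to C7 or by ionisation with loss of configuration, or the C2 hydroxyl closes onto activated C8 to form a cyclic ether. Fallback (sets out from 18, returns at 20): the two C–Br bonds are made separately, with a small preformed leaving group at C2. One equivalent of CBr4/PPh3 at −40 °C gives monobromide 19, now isolated. Ms2O/Et3N at −40 °C converts it into methanesulfonate F11, and LiBr in THF/acetone at −20 to 0 °C displaces the sulfonate in a bimolecular step with inversion to give 20.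

Further compounds
F1 | step 4 | methyl 4-formylfuran-2-carboxylate | COC(=O)c1cc(C=O)co1
F2 | step 4 | methyl 4-[(1R)-1-[(4,4,5,5-tetramethyl-1,3,2-dioxaborolan-2-yl)oxy]but-3-en-1-yl]furan-2-carboxylate | C=CC[C@@H](OB1OC(C)(C)C(C)(C)O1)c1coc(C(=O)OC)c1
F3 | step 4 | methyl 4-[(1R)-1-hydroxybut-3-en-1-yl]furan-2-carboxylate | C=CC[C@@H](O)c1coc(C(=O)OC)c1
F4 | step 4 | methyl 4-[(1R)-1-(pivaloyloxy)but-3-en-1-yl]furan-2-carboxylate | C=CC[C@@H](OC(=O)C(C)(C)C)c1coc(C(=O)OC)c1
F5 | step 4 | methyl 4-[(1R)-4-methyl-1-(pivaloyloxy)pent-3-en-1-yl]furan-2-carboxylate | CC(C)=CC[C@@H](OC(=O)C(C)(C)C)c1coc(C(=O)OC)c1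
F6 | step 4 | methyl (4R,6S)-6-chloro-7,7-dimethyl-4-(pivaloyloxy)-4,5,6,7-tetrahydro-1-benzofuran-2-carboxylate | CC1(C)c2oc(C(=O)OC)cc2[C@H](OC(=O)C(C)(C)C)C[C@@H]1Cl
F7 | step 4 | (4R,6S)-6-chloro-4-hydroxy-7,7-dimethyl-4,5,6,7-tetrahydro-1-benzofuran-2-carboxylic acid | CC1(C)c2oc(C(=O)O)cc2[C@H](O)C[C@@H]1Cl
F8 | step 4 | (4R,6S)-6-chloro-4-hydroxy-7,7-dimethyl-2,7a-epidioxy-2,4,5,6,7,7a-hexahydro-1-benzofuran-2-carboxylic acid | CC1(C)C23OOC(C(=O)O)(C=C2[C@H](O)C[C@@H]1Cl)O3
F9 | step 7 | methyl (2Z)-2-[(4S,6R)-4-chloro-6-hydroxy-3,3-dimethyl-2-oxocyclohexylidene]acetate | CC1(C)C(=O)/C(=C\C(=O)OC)[C@H](O)C[C@@H]1Cl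
F10 | step 7 | methyl (2Z)-2-[(2S,4S,6R)-4-chloro-2,6-dihydroxy-3,3-dimethylcyclohexylidene]acetate | CC1(C)[C@@H](O)/C(=C\C(=O)OC)[C@H](O)C[C@@H]1Cl
F11 | step 10 | (1R,3S,5S,6E)-6-(2-bromoethylidene)-3,5-dichloro-2,2-dimethylcyclohexyl methanesulfonate | CC1(C)[C@@H](OS(C)(=O)=O)/C(=C\CBr)[C@@H](Cl)C[C@@H]1Cl
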